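**Retrosynthetic overview**
1. The target comes from a silyl-protected, epoxide-bearing 7-oxabicyclo[2.2.1]heptane by epoxide → bromohydrin → chlorination with 1,2-bromine shift (sets C–Br), then desilylation.
2. Key disconnection: the tertiary C1–O bond of the oxygen bridge, closed by transannular Markovnikov addition of the ring hydroxyl across the alkene of a 4-methylcyclohex-3-en-1-ol. Ring order: carbocycle first, oxygen bridge second.
3. The cyclohexenol comes from ring-closing metathesis of a diene made by asymmetric allylation of an α-quaternary aldehyde.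
4. The aldehyde comes from an allyl vinyl ether (a second strategic C–O bond, copper-catalysed) that undergoes Claisen rearrangement, joining both halves and setting the vicinal quaternary/tertiary centres by chirality transfer.
5. The halves are an (S)-linalool-derived secondary allylic alcohol and a sulcatone-derived (E)-vinyl iodide carrying a Shi epoxide as the masked bromochloride.

Assumption 1: (S)-(+)-linalool of at least 95% ee and 6-methylhept-5-en-2-one (sulcatone) are bought; all reagents are catalogue items.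
Assumption 2: zinc and boron alkoxides cleaved at work-up are written as the free alcohols, and species that cannot be intercepted (ion pairs, the chlorosulfite, the twisted alkene) are explained in the Why lines and not numbered.

Step 1
Reactants: 1 (S)-(+)-linalool [(3S)-3,7-dimethylocta-1,6-dien-3-ol]
Product: 2 triethyl{[(3S)-3,7-dimethylocta-1,6-dien-3-yl]oxy}silane
Conditions: TESOTf, 2,6-lutidine, CH2Cl2, −78 to 0 °C
Reagents that add atoms: triethylsilyl trifluoromethanesulfonate, CC[Si](CC)(CC)OS(=O)(=O)C(F)(F)F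
Why: Silyl ether protection of a tertiary alcohol by a silyl triflate with a hindered pyridine base; no bond to the stereocentre is touched, and the ether later keeps the vinyl carbinol out of the metathesis and out of the bridge closure.

Step 2
Reactants: 2 triethyl{[(3S)-3,7-dimethylocta-1,6-dien-3-yl]oxy}silane
Product: 4 (2E,6S)-2,6-dimethyl-6-[(triethylsilyl)oxy]octa-2,7-dienal, via allylic alcohol 3 (not isolated)
Conditions: SeO2 (1.5 equiv), pyridine (0.3 equiv), 1,4-dioxane, 80 °C
Reagents that add atoms: selenium dioxide, O=[Se]=O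
Why: Riley allylic oxidation (ene reaction then [2,3]-sigmatropic shift) is selective for the (E)-methyl of the gem-dimethyl alkene and carries the first-formed allylic alcohol on to the (E)-enal; no stereocentre is formed and the vinyl group has no allylic hydrogen.

Step 3
Reactants: 4 (2E,6S)-2,6-dimethyl-6-[(triethylsilyl)oxy]octa-2,7-dienal
Product: 5 (3S,4E,8S)-4,8-dimethyl-8-[(triethylsilyl)oxy]deca-4,9-dien-3-ol
Conditions: Et2Zn (2 equiv), (2S)-(−)-3-exo-morpholinoisoborneol [(−)-MIB, 5 mol%], hexane/toluene, 0 °C; aq. NH4Cl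
Reagents that add atoms: diethylzinc, CC[Zn]CC
Why: Amino-alcohol-catalysed enantioselective 1,2-addition of a dialkylzinc to an aldehyde (Noyori type); (−)-MIB directs ethyl to the Si face of the enal and so sets the (3S)-carbinol that later relays chirality in the Claisen step.

Step 4
Reactants: 6 sulcatone (6-methylhept-5-en-2-one)
Product: 8 6-methylhept-5-en-1-yne, via enol phosphate 7 (not isolated)
Conditions: LiN(iPr)2 (1.1 equiv), THF, −78 °C; ClP(O)(OEt)2; then LiN(iPr)2 (2.3 equiv), −78 °C to rt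
Reagents that add atoms: none
Why: Negishi methyl ketone to alkyne conversion: the kinetic methyl-side enolate is trapped on oxygen as the enol phosphate and excess amide base eliminates phosphate to give the terminal alkyne.

Step 5
Reactants: 8 6-methylhept-5-en-1-yne
Product: 10 (1E)-1-iodo-2,6-dimethylhepta-1,5-diene, via alkenylalane 9 (not isolated)
Conditions: AlMe3 (2 equiv), Cp2ZrCl2 (0.25 equiv), CH2Cl2, 0 °C to rt; then I2, THF, −30 °C
Reagents that add atoms: trimethylaluminium, C[Al](C)C; iodine, II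
Why: Negishi zirconium-catalysed carboalumination: syn addition of methyl and aluminium across the alkyne and iodinolysis with retention give only the (E)-vinyl iodide, which fixes the geometry of the later enol ether.

Step 6
Reactants: 10 (1E)-1-iodo-2,6-dimethylhepta-1,5-diene
Product: 11 (3R)-3-[(3E)-4-iodo-3-methylbut-3-en-1-yl]-2,2-dimethyloxirane
Conditions: D-fructose-derived Shi ketone (1,2:4,5-di-O-isopropylidene-β-D-erythro-2,3-hexodiulo-2,6-pyranose, 30 mol%), Oxone (2KHSO5·KHSO4·K2SO4), K2CO3, Bu4NHSO4, MeCN/CH2(OMe)2/aq. Na2B4O7 buffer, 0 °C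
Reagents that add atoms: potassium peroxymonosulfate, [K+].[O-]S(=O)(=O)OO
Why: Shi asymmetric epoxidation (chiral dioxirane, spiro transition state) reacts only with the electron-rich trisubstituted alkene and gives the (R)-epoxide that is the later C–Br carbon; it also masks this alkene during metathesis.

Step 7
Reactants: 5 (3S,4E,8S)-4,8-dimethyl-8-[(triethylsilyl)oxy]deca-4,9-dien-3-ol; 11 (3R)-3-[(3E)-4-iodo-3-methylbut-3-en-1-yl]-2,2-dimethyloxirane
Product: 13 (2S,3R,4E)-2-{2-[(2R)-3,3-dimethyloxiran-2-yl]ethyl}-2,4-dimethyl-3-{(3S)-3-methyl-3-[(triethylsilyl)oxy]pent-4-en-1-yl}hept-4-enal, via allyl vinyl ether 12 (not isolated)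
Conditions: CuI (10 mol%), 3,4,7,8-tetramethyl-1,10-phenanthroline (20 mol%), Cs2CO3 (2 equiv), o-xylene, 110 °C then 140 °C
Reagents that add atoms: none
Why: Copper-catalysed Ullmann-type C–O coupling of the vinyl iodide with the allylic alcohol (geometry retained) followed by thermal Claisen rearrangement through a chair transition state with ethyl equatorial: the (E)-enol ether and (E)-allyl unit set the relative arrangement of the two chains and the (S)-carbinol relays its chirality suprafacially to the (2S,3R) pair (about 9:1 expected, minor isomer removed later).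

Step 8
Reactants: 13 (2S,3R,4E)-2-{2-[(2R)-3,3-dimethyloxiran-2-yl]ethyl}-2,4-dimethyl-3-{(3S)-3-methyl-3-[(triethylsilyl)oxy]pent-4-en-1-yl}hept-4-enal
Product: 14 (4R,5S,6R,7E)-5-{2-[(2R)-3,3-dimethyloxiran-2-yl]ethyl}-5,7-dimethyl-6-{(3S)-3-methyl-3-[(triethylsilyl)oxy]pent-4-en-1-yl}deca-1,7-dien-4-ol
Conditions: (+)-Ipc2B(allyl), Et2O, −78 °C; then NaOH, H2O2, 0 °C
Reagents that add atoms: (+)-B-allyldiisopinocampheylborane, C=CCB([C@H]1C[C@H]2C[C@@H]([C@@H]1C)C2(C)C)[C@H]1C[C@H]2C[C@@H]([C@@H]1C)C2(C)C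
Why: Brown asymmetric allylboration via a chair six-membered transition state; the α-pinene-derived reagent delivers allyl to the Re face of the aldehyde under reagent control and sets the (4R)-alcohol that will become the bridge oxygen.

Step 9
Reactants: 14 (4R,5S,6R,7E)-5-{2-[(2R)-3,3-dimethyloxiran-2-yl]ethyl}-5,7-dimethyl-6-{(3S)-3-methyl-3-[(triethylsilyl)oxy]pent-4-en-1-yl}deca-1,7-dien-4-ol
Product: 15 (1R,5R,6S)-6-{2-[(2R)-3,3-dimethyloxiran-2-yl]ethyl}-4,6-dimethyl-5-{(3S)-3-methyl-3-[(triethylsilyl)oxy]pent-4-en-1-yl}cyclohex-3-en-1-ol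
Conditions: second-generation Grubbs catalyst RuCl2(=CHPh)(H2IMes)(PCy3) (5 mol%), toluene, 70 °C
Reagents that add atoms: none
Why: Ring-closing olefin metathesis between the allyl terminus and the trisubstituted alkene closes the cyclohexene with loss of but-1-ene; the epoxide and the hindered silyloxy vinyl group do not take part and no stereocentre changes.

Step 10
Reactants: 15 (1R,5R,6S)-6-{2-[(2R)-3,3-dimethyloxiran-2-yl]ethyl}-4,6-dimethyl-5-{(3S)-3-methyl-3-[(triethylsilyl)oxy]pent-4-en-1-yl}cyclohex-3-en-1-ol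
Product: 16 triethyl{[(3S)-5-{(1S,2S,3S,4R)-3-{2-[(2R)-3,3-dimethyloxiran-2-yl]ethyl}-1,3-dimethyl-7-oxabicyclo[2.2.1]heptan-2-yl}-3-methylpent-1-en-3-yl]oxy}silane
Conditions: hν (254 nm, quartz), p-xylene (20 equiv, sensitiser), degassed cyclohexane, 0.005 M, 15 °C
Reagents that add atoms: none
Why: Proposed new method: sensitised photochemical transannular hydroalkoxylation; triplet energy transfer from p-xylene twists only the endocyclic trisubstituted alkene into a short-lived strained E-cyclohexene whose π bond is basic enough to take the proton of the axial homoallylic hydroxyl at C3, and the tertiary cation/alkoxide pair so formed collapses across the ring, which can only give the cis 1,4-bridge and thus sets C1 of the bicycle as S; acyclic alkenes merely relax, and no acid or metal is present to touch the epoxide or silyl ether; the closest known reaction type is the xylene-sensitised Markovnikov photoaddition of alcohols to 1-alkylcyclohexenes (photoprotonation through the trans-cycloalkene), not yet used transannularly to close a 7-oxabicyclo[2.2.1]heptane.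

Step 11
Reactants: 16 triethyl{[(3S)-5-{(1S,2S,3S,4R)-3-{2-[(2R)-3,3-dimethyloxiran-2-yl]ethyl}-1,3-dimethyl-7-oxabicyclo[2.2.1]heptan-2-yl}-3-methylpent-1-en-3-yl]oxy}silane
Product: 17 (3R)-2-bromo-5-[(1R,2S,3S,4S)-2,4-dimethyl-3-{(3S)-3-methyl-3-[(triethylsilyl)oxy]pent-4-en-1-yl}-7-oxabicyclo[2.2.1]heptan-2-yl]-2-methylpentan-3-ol
Conditions: LiBr (3 equiv), AcOH (3 equiv), THF, 0 °C to rt
Reagents that add atoms: lithium bromide, [Li+].[Br-]
Why: Acid-assisted epoxide ring opening by bromide at the tertiary carbon (borderline SN1, Markovnikov regiochemistry); the C–O bond at the secondary carbon is not broken, so the (R)-carbinol is kept.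

Step 12
Reactants: 17 (3R)-2-bromo-5-[(1R,2S,3S,4S)-2,4-dimethyl-3-{(3S)-3-methyl-3-[(triethylsilyl)oxy]pent-4-en-1-yl}-7-oxabicyclo[2.2.1]heptan-2-yl]-2-methylpentan-3-ol
Product: 18 triethyl{[(3S)-5-{(1S,2S,3S,4R)-3-[(3S)-3-bromo-4-chloro-4-methylpentyl]-1,3-dimethyl-7-oxabicyclo[2.2.1]heptan-2-yl}-3-methylpent-1-en-3-yl]oxy}silane
Conditions: SOCl2 (1.5 equiv), pyridine (3 equiv), Et2O, −20 to 0 °C
Reagents that add atoms: thionyl chloride, O=S(Cl)Cl
Why: Deoxychlorination with neighbouring-group participation: the chlorosulfite is expelled by backside attack of the vicinal bromine (inversion at the secondary carbon) and chloride opens the bromonium ion at the tertiary carbon, so bromine ends on the secondary carbon as (S) and chlorine on the dimethyl carbon.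

Step 13
Reactants: 18 triethyl{[(3S)-5-{(1S,2S,3S,4R)-3-[(3S)-3-bromo-4-chloro-4-methylpentyl]-1,3-dimethyl-7-oxabicyclo[2.2.1]heptan-2-yl}-3-methylpent-1-en-3-yl]oxy}silane
Product: 19 (3S)-5-{(1S,2S,3S,4R)-3-[(3S)-3-bromo-4-chloro-4-methylpentyl]-1,3-dimethyl-7-oxabicyclo[2.2.1]heptan-2-yl}-3-methylpent-1-en-3-ol
Conditions: HF·pyridine, pyridine, THF, 0 °C
Reagents that add atoms: none
Why: Fluoride-mediated desilylation of the tertiary silyl ether under pyridine-buffered conditions that leave the alkyl halides, the bridged ether and the tertiary allylic alcohol untouched.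

**Compound list**
1 | (S)-(+)-linalool [(3S)-3,7-dimethylocta-1,6-dien-3-ol] | C=C[C@@](C)(O)CCC=C(C)C | starting material
2 | triethyl{[(3S)-3,7-dimethylocta-1,6-dien-3-yl]oxy}silane | C=C[C@@](C)(O[Si](CC)(CC)CC)CCC=C(C)C | intermediate
3 | (2E,6S)-2,6-dimethyl-6-[(triethylsilyl)oxy]octa-2,7-dien-1-ol | C=C[C@@](C)(O[Si](CC)(CC)CC)CC/C=C(\C)CO | intermediate
4 | (2E,6S)-2,6-dimethyl-6-[(triethylsilyl)oxy]octa-2,7-dienal | C=C[C@@](C)(O[Si](CC)(CC)CC)CC/C=C(\C)C=O | intermediate
5 | (3S,4E,8S)-4,8-dimethyl-8-[(triethylsilyl)oxy]deca-4,9-dien-3-ol | C=C[C@@](C)(O[Si](CC)(CC)CC)CC/C=C(\C)[C@H](CC)O | intermediate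
6 | sulcatone (6-methylhept-5-en-2-one) | CC(=O)CCC=C(C)C | starting material
7 | diethyl 6-methylhepta-1,5-dien-2-yl phosphate | C=C(CCC=C(C)C)OP(=O)(OCC)OCC | intermediate
8 | 6-methylhept-5-en-1-yne | C#CCCC=C(C)C | intermediate
9 | [(1E)-2,6-dimethylhepta-1,5-dien-1-yl]dimethylalane | C[Al](C)/C=C(\C)CCC=C(C)C | intermediate
10 | (1E)-1-iodo-2,6-dimethylhepta-1,5-diene | I/C=C(\C)CCC=C(C)C | intermediate
11 | (3R)-3-[(3E)-4-iodo-3-methylbut-3-en-1-yl]-2,2-dimethyloxirane | I/C=C(\C)CC[C@H]1OC1(C)C | intermediate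
12 | (3R)-3-[(3E)-4-{[(3S,4E,8S)-4,8-dimethyl-8-[(triethylsilyl)oxy]deca-4,9-dien-3-yl]oxy}-3-methylbut-3-en-1-yl]-2,2-dimethyloxirane | C=C[C@@](C)(O[Si](CC)(CC)CC)CC/C=C(\C)[C@H](CC)O/C=C(\C)CC[C@H]1OC1(C)C | intermediate
13 | (2S,3R,4E)-2-{2-[(2R)-3,3-dimethyloxiran-2-yl]ethyl}-2,4-dimethyl-3-{(3S)-3-methyl-3-[(triethylsilyl)oxy]pent-4-en-1-yl}hept-4-enal | O=C[C@@](C)(CC[C@H]1OC1(C)C)[C@H](CC[C@](C)(O[Si](CC)(CC)CC)C=C)/C(C)=C/CC | intermediate
14 | (4R,5S,6R,7E)-5-{2-[(2R)-3,3-dimethyloxiran-2-yl]ethyl}-5,7-dimethyl-6-{(3S)-3-methyl-3-[(triethylsilyl)oxy]pent-4-en-1-yl}deca-1,7-dien-4-ol | C=CC[C@@H](O)[C@@](C)(CC[C@H]1OC1(C)C)[C@H](CC[C@](C)(O[Si](CC)(CC)CC)C=C)/C(C)=C/CC | intermediate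
15 | (1R,5R,6S)-6-{2-[(2R)-3,3-dimethyloxiran-2-yl]ethyl}-4,6-dimethyl-5-{(3S)-3-methyl-3-[(triethylsilyl)oxy]pent-4-en-1-yl}cyclohex-3-en-1-ol | CC1=CC[C@@H](O)[C@@](C)(CC[C@H]2OC2(C)C)[C@@H]1CC[C@](C)(O[Si](CC)(CC)CC)C=C | intermediate
16 | triethyl{[(3S)-5-{(1S,2S,3S,4R)-3-{2-[(2R)-3,3-dimethyloxiran-2-yl]ethyl}-1,3-dimethyl-7-oxabicyclo[2.2.1]heptan-2-yl}-3-methylpent-1-en-3-yl]oxy}silane | C=C[C@@](C)(O[Si](CC)(CC)CC)CC[C@H]1[C@](C)(CC[C@H]3OC3(C)C)[C@H]2CC[C@]1(C)O2 | intermediate
17 | (3R)-2-bromo-5-[(1R,2S,3S,4S)-2,4-dimethyl-3-{(3S)-3-methyl-3-[(triethylsilyl)oxy]pent-4-en-1-yl}-7-oxabicyclo[2.2.1]heptan-2-yl]-2-methylpentan-3-ol | C=C[C@@](C)(O[Si](CC)(CC)CC)CC[C@H]1[C@](C)(CC[C@@H](O)C(C)(C)Br)[C@H]2CC[C@]1(C)O2 | intermediate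
18 | triethyl{[(3S)-5-{(1S,2S,3S,4R)-3-[(3S)-3-bromo-4-chloro-4-methylpentyl]-1,3-dimethyl-7-oxabicyclo[2.2.1]heptan-2-yl}-3-methylpent-1-en-3-yl]oxy}silane | C=C[C@@](C)(O[Si](CC)(CC)CC)CC[C@H]1[C@](C)(CC[C@H](Br)C(C)(C)Cl)[C@H]2CC[C@]1(C)O2 | intermediate
19 | (3S)-5-{(1S,2S,3S,4R)-3-[(3S)-3-bromo-4-chloro-4-methylpentyl]-1,3-dimethyl-7-oxabicyclo[2.2.1]heptan-2-yl}-3-methylpent-1-en-3-ol | C=C[C@@](C)(O)CC[C@H]1[C@](C)(CC[C@H](Br)C(C)(C)Cl)[C@H]2CC[C@]1(C)O2 | target

**Step count and risks**
Total step count: 13. Longest linear sequence: 10 steps (1, 2, 3, 7, 8, 9, 10, 11, 12, 13); steps 4 to 6 are the three-step side branch.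

The three steps most likely to fail:

Step 10 (the new photochemical bridge closure). The tertiary cation may lose a proton to give the photo-inert exocyclic alkene instead of closing, and the quantum yield may be low. The fallback uses known chemistry and sets out from 15. NIS with NaHCO3 in CH2Cl2 at 0 °C effects anti iodoetherification, the hydroxyl attacking the tertiary alkene carbon, to give the endo-iodo bridged ether F1. Radical deiodination with Bu3SnH and AIBN in toluene at 80 °C then removes the iodine, and the route is rejoined at 16.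

Step 7 (C–O coupling and Claisen rearrangement). The secondary allylic alcohol and the trisubstituted vinyl iodide are both hindered, and 140 °C may erode material or the chair/boat preference. The fallback sets out from 11. Miyaura borylation (B2pin2, PdCl2(dppf), KOPh, toluene, 50 °C) gives the (E)-alkenyl pinacol boronate F2. Oxidative coupling of F2 with 5, promoted by Cu(OAc)2 (Et3N, 4 Å sieves, air, CH2Cl2, room temperature; Chan–Lam–Evans type), gives allyl vinyl ether 12, now isolated. Heating 12 in toluene at 140 °C (Claisen) rejoins the route at 13.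

Step 12 (chlorination with bromine shift). Elimination from the bromonium ion to an allylic bromide, or chloride attack at the secondary carbon, would lower yield or scramble the halogens. The fallback sets out from 16 and reverses the order of halogen entry. LiCl with AcOH in THF opens the epoxide at the tertiary carbon to the (R)-chlorohydrin F3. Appel bromination (CBr4, PPh3, CH2Cl2, 0 °C to room temperature) then replaces the secondary hydroxyl by bromide with inversion, and the route is rejoined at 18.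

**Further compounds**
F1 | step 10 | triethyl{[(3S)-5-{(1R,2S,3S,4R,6R)-3-{2-[(2R)-3,3-dimethyloxiran-2-yl]ethyl}-6-iodo-1,3-dimethyl-7-oxabicyclo[2.2.1]heptan-2-yl}-3-methylpent-1-en-3-yl]oxy}silane (iodine endo, anti to the oxygen bridge) | C=C[C@@](C)(O[Si](CC)(CC)CC)CC[C@H]1[C@](C)(CC[C@H]3OC3(C)C)[C@H]2C[C@@H](I)[C@]1(C)O2
F2 | step 7 | 2-[(1E)-4-[(2R)-3,3-dimethyloxiran-2-yl]-2-methylbut-1-en-1-yl]-4,4,5,5-tetramethyl-1,3,2-dioxaborolane | CC1(C)OB(/C=C(\C)CC[C@H]2OC2(C)C)OC1(C)C
F3 | step 12 | (3R)-2-chloro-5-[(1R,2S,3S,4S)-2,4-dimethyl-3-{(3S)-3-methyl-3-[(triethylsilyl)oxy]pent-4-en-1-yl}-7-oxabicyclo[2.2.1]heptan-2-yl]-2-methylpentan-3-ol | C=C[C@@](C)(O[Si](CC)(CC)CC)CC[C@H]1[C@](C)(CC[C@@H](O)C(C)(C)Cl)[C@H]2CC[C@]1(C)O2
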